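## Retrosynthetic overview

1. Feature: in unit B the benzene ring (C4a, C5, C6, C7, C8, C8a) has oxygen on C7 and C8a, on either side of the aryl-bearing C8, and carbon (C4) on C4a. This is a 3-aryl-2,4-dihydroxybenzoyl unit, the aldol fold of a 3,5,7-tricarbonyl heptanoate that carries the aryl group on its C4.
2. The lactone of unit C is made last, by propiolate annulation of the freed, symmetric resorcinol ring. The lactone of unit B and the C3–O–C7 ether to unit A come from a Perkin condensation of salicylaldehyde 14 with (coumarin-7-yloxy)acetic acid 18.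
3. The benzene ring of unit B arises by forming bond C4a–C5 when alkoxide refolds the 4-pyranone-2-acetate 9 into resorcylate 11. The crowded C8–C8' bond is never coupled, because it is the benzylic C–aryl bond of acid 1.
4. Pyranone 9 comes from beta-keto ester 4 (from 1 and Meldrum's acid) by gamma-acylation of its dianion with Weinreb amide 6 and acid cyclodehydration.
5. Ring order: benzene ring of unit C and unit A (bought) → 4-pyranone → benzene ring B → lactone B → lactone C.

Key step: step 6

Assumption: the target SMILES carries no stereodescriptor and the molecule has no stereocentre. The C8–C8' axis becomes stereogenic only in step 14 and is taken as racemic.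

## Route

Step 1
Reactants: 1 2,6-dimethoxyphenylacetic acid; 2 Meldrum's acid
Product: 3 5-[2-(2,6-dimethoxyphenyl)-1-hydroxyethylidene]-2,2-dimethyl-1,3-dioxane-4,6-dione
Conditions: dicyclohexylcarbodiimide (1.1 equiv), DMAP (1.2 equiv), CH2Cl2, 0 °C to rt
Reagents that add atoms: none
Why: Carbodiimide activation of the acid and C-acylation of the very acidic Meldrum's acid is routine for arylacetic acids, and the product rests as its hydrogen-bonded enol.

Step 2
Reactants: 3 acyl Meldrum's acid
Product: 4 ethyl 4-(2,6-dimethoxyphenyl)-3-oxobutanoate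
Conditions: EtOH, reflux
Reagents that add atoms: ethanol, CCO
Why: Heating an acyl Meldrum's acid in an alcohol opens the dioxanedione with loss of acetone and CO2 (alcoholysis of acyl Meldrum's acids), the standard two-carbon homologation of an acid to its beta-keto ester.

Step 3
Reactants: 5 methyl 3,3-dimethoxypropanoate
Product: 6 N,3,3-trimethoxy-N-methylpropanamide
Conditions: MeNH(OMe)·HCl (1.5 equiv), i-PrMgCl (3 equiv), THF, −20 °C
Reagents that add atoms: N,O-dimethylhydroxylamine hydrochloride, CNOC.Cl
Why: The chloromagnesium amide made in the flask displaces methoxide at low temperature (Weinreb amide synthesis by ester aminolysis), and the amide is preferred to ester 5 as acyl donor because its alpha-protons are less acidic and its adduct does not collapse before the quench.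

Step 4
Reactants: 4 ethyl 4-(2,6-dimethoxyphenyl)-3-oxobutanoate; 6 N,3,3-trimethoxy-N-methylpropanamide
Product: 8 ethyl 4-(2,6-dimethoxyphenyl)-7,7-dimethoxy-3,5-dioxoheptanoate (racemic, largely enolised), via dilithio dianion 7 (not isolated)
Conditions: LiN(i-Pr)2 (2.2 equiv), THF, −78 to 0 °C; then 6, −78 to 0 °C; aq. NH4Cl
Reagents that add atoms: none
Why: The beta-keto ester dianion reacts only at its more basic benzylic terminus, and gamma-acylation by a Weinreb amide (Weinreb ketone synthesis) holds the adduct as a lithium chelate, so the more acidic product cannot quench unreacted dianion and no excess base is left to eliminate methanol from the acetal.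

Step 5
Reactants: 8 ethyl 4-(2,6-dimethoxyphenyl)-7,7-dimethoxy-3,5-dioxoheptanoate
Product: 9 ethyl 2-[3-(2,6-dimethoxyphenyl)-4-oxo-4H-pyran-2-yl]acetate
Conditions: CF3CO2H, CH2Cl2, rt
Reagents that add atoms: none
Why: Acid ionises the acetal, the enol oxygen of the C3 ketone closes on C7 in a six-membered ring and two molecules of methanol are lost (acid cyclodehydration of a masked 1,3,5-tricarbonyl compound to a 4-pyranone), O-closure being the kinetic path in acid, while any C-closed material would be 11 itself.

Step 6
Reactants: 9 ethyl 2-[3-(2,6-dimethoxyphenyl)-4-oxo-4H-pyran-2-yl]acetate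
Product: 11 ethyl 2,4-dihydroxy-3-(2,6-dimethoxyphenyl)benzoate, via ring-opened ethoxy enone 10 (not isolated)
Conditions: NaOEt (2.5 equiv), dry EtOH, reflux; then 1 M HCl, 0 °C
Reagents that add atoms: none
Why: Ethoxide adds to C6, the only unsubstituted position next to the ring oxygen, and the C6–O1 bond breaks, which lays the chain open as the 7-ethoxy enone 10 with C7 still at the aldehyde oxidation level. The methylene between the ester and the C3 ketone then adds to C7 and ethoxide leaves again, a vinylogous aldol condensation that forms C4a–C5 of unit B by a 6-endo-trig addition–elimination, and tautomerisation of the two ring ketones gives the arene. The closest known reaction type is the base-induced conversion of 4-pyranones, taken as masked 1,3,5-tricarbonyl chains, into resorcinols, for example 2,6-dimethyl-4-pyranone into orcinol. No stereocentre is formed. C–C closure has to beat O-reclosure and Claisen closure onto the ester: every O-closure is reversible in ethoxide whereas aromatisation is not, and the enol-ether terminus offers neither a nucleophilic C6 nor a free formyl group, so the phloroglucinol path and the deformylation to be feared in aqueous KOH are shut off. Ethoxide in ethanol also matches the ester, so saponification with decarboxylation and ester exchange cannot alter the product.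

Step 7
Reactants: 11 ethyl 2,4-dihydroxy-3-(2,6-dimethoxyphenyl)benzoate
Product: 12 ethyl 2-hydroxy-4-methoxy-3-(2,6-dimethoxyphenyl)benzoate
Conditions: MeI (1.05 equiv), K2CO3 (1.1 equiv), acetone, rt to 40 °C
Reagents that add atoms: iodomethane, CI
Why: The 2-OH is tied up in a hydrogen bond to the ester carbonyl and is less acidic than the 4-OH para to the ester, so one equivalent of MeI under weak base alkylates O4 only (Williamson etherification with the usual selectivity of 2,4-dihydroxybenzoates).

Step 8
Reactants: 12 ethyl 2-hydroxy-4-methoxy-3-(2,6-dimethoxyphenyl)benzoate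
Product: 13 2-(2,6-dimethoxyphenyl)-6-(hydroxymethyl)-3-methoxyphenol
Conditions: LiAlH4 (2 equiv), THF, 0 °C; aq. potassium sodium tartrate
Reagents that add atoms: none
Why: LiAlH4 reduces the salicylate ester through its aluminium phenoxide to the benzylic alcohol (hydride reduction of an ester), and low temperature plus a neutral work-up keep the electron-rich o-hydroxybenzyl alcohol from ionising to a quinone methide.

Step 9
Reactants: 13 2-(2,6-dimethoxyphenyl)-6-(hydroxymethyl)-3-methoxyphenol
Product: 14 2-hydroxy-4-methoxy-3-(2,6-dimethoxyphenyl)benzaldehyde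
Conditions: activated MnO2 (10 equiv), CH2Cl2, rt
Reagents that add atoms: none
Why: Activated MnO2 oxidises benzylic alcohols selectively and stops at the aldehyde (heterogeneous benzylic oxidation), which is stabilised here by its hydrogen bond to the free ortho phenol.

Step 10
Reactants: 15 umbelliferone; 16 tert-butyl bromoacetate
Product: 17 tert-butyl 2-[(2-oxo-2H-chromen-7-yl)oxy]acetate
Conditions: K2CO3, acetone, reflux
Reagents that add atoms: none
Why: The acidic 7-OH of umbelliferone is alkylated by the alpha-bromo ester under weak base (Williamson etherification) without opening the lactone.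

Step 11
Reactants: 17 tert-butyl 2-[(2-oxo-2H-chromen-7-yl)oxy]acetate
Product: 18 2-[(2-oxo-2H-chromen-7-yl)oxy]acetic acid
Conditions: CF3CO2H, CH2Cl2, rt
Reagents that add atoms: none
Why: Acidolysis of the tert-butyl ester (E1 loss of isobutene) frees the acid without the aqueous base that would open the coumarin lactone.

Step 12
Reactants: 14 2-hydroxy-4-methoxy-3-(2,6-dimethoxyphenyl)benzaldehyde; 18 2-[(2-oxo-2H-chromen-7-yl)oxy]acetic acid
Product: 20 8-(2,6-dimethoxyphenyl)-7-methoxy-3-[(2-oxo-2H-chromen-7-yl)oxy]-2H-chromen-2-one, via O-acylated salicylaldehyde 19 (not isolated)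
Conditions: Ac2O, Et3N, 120 °C
Reagents that add atoms: none
Why: Ac2O activates acid 18, the phenol of 14 is acylated to 19, and the aryloxy-activated methylene then condenses intramolecularly with the aldehyde and loses water (Perkin condensation, the standard entry to 3-aryloxycoumarins), which closes the lactone of unit B and places the C3–O bond to unit A in one operation.

Step 13
Reactants: 20 8-(2,6-dimethoxyphenyl)-7-methoxy-3-[(2-oxo-2H-chromen-7-yl)oxy]-2H-chromen-2-one
Product: 21 8-(2,6-dihydroxyphenyl)-7-hydroxy-3-[(2-oxo-2H-chromen-7-yl)oxy]-2H-chromen-2-one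
Conditions: BBr3 (10 equiv), CH2Cl2, −78 °C to rt; then ice water
Reagents that add atoms: none
Why: BBr3 cleaves the three aryl methyl ethers by bromide attack on the methyl carbons (Lewis acid ether cleavage), whereas the C3–O–C7 ether offers only sp2 carbons and the two lactones merely bind extra reagent and are released on hydrolysis.

Step 14
Reactants: 21 8-(2,6-dihydroxyphenyl)-7-hydroxy-3-[(2-oxo-2H-chromen-7-yl)oxy]-2H-chromen-2-one; 22 ethyl propiolate
Product: 23 triumbelletin, 7,7'-dihydroxy-3-[(2-oxo-2H-chromen-7-yl)oxy]-8,8'-bichromene-2,2'-dione (racemic axis)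
Conditions: 22 (1.2 equiv), ZnCl2 (1.5 equiv), dioxane, 100 °C
Reagents that add atoms: none
Why: ZnCl2 promotes a Pechmann-type annulation of phenols by propiolate (C-alkenylation ortho to one OH and para to the other, then lactonisation with loss of ethanol); the free resorcinol ring is by far the most nucleophilic arene in 21, its two reactive positions are equivalent by symmetry, and the first annulation deactivates it against a second.

## Compound list

1 | 2,6-dimethoxyphenylacetic acid | COc1cccc(OC)c1CC(=O)O | starting material
2 | Meldrum's acid | CC1(C)OC(=O)CC(=O)O1 | starting material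
3 | 5-[2-(2,6-dimethoxyphenyl)-1-hydroxyethylidene]-2,2-dimethyl-1,3-dioxane-4,6-dione | COc1cccc(OC)c1CC(O)=C1C(=O)OC(C)(C)OC1=O | intermediate
4 | ethyl 4-(2,6-dimethoxyphenyl)-3-oxobutanoate | CCOC(=O)CC(=O)Cc1c(OC)cccc1OC | intermediate
5 | methyl 3,3-dimethoxypropanoate | COC(CC(=O)OC)OC | starting material
6 | N,3,3-trimethoxy-N-methylpropanamide | COC(CC(=O)N(C)OC)OC | intermediate
7 | dilithio dianion of 4 (not isolated) | CCOC([O-])=CC([O-])=Cc1c(OC)cccc1OC.[Li+].[Li+] | intermediate
8 | ethyl 4-(2,6-dimethoxyphenyl)-7,7-dimethoxy-3,5-dioxoheptanoate (racemic, labile methine) | CCOC(=O)CC(=O)C(C(=O)CC(OC)OC)c1c(OC)cccc1OC | intermediate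
9 | ethyl 2-[3-(2,6-dimethoxyphenyl)-4-oxo-4H-pyran-2-yl]acetate | CCOC(=O)Cc1occc(=O)c1-c1c(OC)cccc1OC | intermediate
10 | ethyl (E)-4-(2,6-dimethoxyphenyl)-7-ethoxy-3,5-dioxohept-6-enoate (not isolated) | CCO/C=C/C(=O)C(C(=O)CC(=O)OCC)c1c(OC)cccc1OC | intermediate
11 | ethyl 2,4-dihydroxy-3-(2,6-dimethoxyphenyl)benzoate | CCOC(=O)c1ccc(O)c(-c2c(OC)cccc2OC)c1O | intermediate
12 | ethyl 2-hydroxy-4-methoxy-3-(2,6-dimethoxyphenyl)benzoate | CCOC(=O)c1ccc(OC)c(-c2c(OC)cccc2OC)c1O | intermediate
13 | 2-(2,6-dimethoxyphenyl)-6-(hydroxymethyl)-3-methoxyphenol | OCc1ccc(OC)c(-c2c(OC)cccc2OC)c1O | intermediate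
14 | 2-hydroxy-4-methoxy-3-(2,6-dimethoxyphenyl)benzaldehyde | O=Cc1ccc(OC)c(-c2c(OC)cccc2OC)c1O | intermediate
15 | umbelliferone | O=c1ccc2ccc(O)cc2o1 | starting material
16 | tert-butyl bromoacetate | CC(C)(C)OC(=O)CBr | starting material
17 | tert-butyl 2-[(2-oxo-2H-chromen-7-yl)oxy]acetate | CC(C)(C)OC(=O)COc1ccc2ccc(=O)oc2c1 | intermediate
18 | 2-[(2-oxo-2H-chromen-7-yl)oxy]acetic acid | OC(=O)COc1ccc2ccc(=O)oc2c1 | intermediate
19 | 6-formyl-3-methoxy-2-(2,6-dimethoxyphenyl)phenyl 2-[(2-oxo-2H-chromen-7-yl)oxy]acetate (not isolated) | O=Cc1ccc(OC)c(-c2c(OC)cccc2OC)c1OC(=O)COc1ccc2ccc(=O)oc2c1 | intermediate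
20 | 8-(2,6-dimethoxyphenyl)-7-methoxy-3-[(2-oxo-2H-chromen-7-yl)oxy]-2H-chromen-2-one | COc1ccc2cc(Oc3ccc4ccc(=O)oc4c3)c(=O)oc2c1-c1c(OC)cccc1OC | intermediate
21 | 8-(2,6-dihydroxyphenyl)-7-hydroxy-3-[(2-oxo-2H-chromen-7-yl)oxy]-2H-chromen-2-one | Oc1ccc2cc(Oc3ccc4ccc(=O)oc4c3)c(=O)oc2c1-c1c(O)cccc1O | intermediate
22 | ethyl propiolate | C#CC(=O)OCC | starting material
23 | triumbelletin | O=c1ccc2ccc(Oc3cc4ccc(O)c(-c5c(O)ccc6ccc(=O)oc56)c4oc3=O)cc2o1 | target

## Step count and risks

Total step count: 14.
Longest linear sequence: 11 steps (1, 2, 4, 5, 6, 7, 8, 9, 12, 13, 14).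

The three steps most likely to fail:

**Step 6 (key step).**
- Risk: deprotonation of the acidic side-chain methylene may turn the pyranone into an anion that resists ethoxide addition. O-reclosure may keep returning the opened chain to the pyranone. On long heating, retro-Claisen scission of the chain may overtake the C–C closure.
- Fallback: it sets out from 9 and comes back at 12, so step 7 is saved as well. The activation is changed from anionic to cationic.
- The pyranone carbonyl oxygen is methylated with MeOTf in CH2Cl2 to give 2-(2-ethoxy-2-oxoethyl)-3-(2,6-dimethoxyphenyl)-4-methoxypyrylium triflate F1.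
- In aqueous NaOAc/MeCN at room temperature this cation should take up water at its free C6 and open. The ester methylene should then condense with the non-enolisable aldehyde so released.
- This is the known pyrylium-to-arene ring transformation of 2-alkylpyrylium salts, and it delivers the 4-O-methyl resorcylate 12 directly.

**Step 4.**
- Risk: acylation at the hindered, stabilised benzylic terminus of the dianion may be slow. Proton transfer from the alpha-CH2 of the amide and beta-elimination of methanol could then consume both partners.
- Fallback: it sets out from 4 and 6 and comes back at 8. The acylation is replaced by an aldol addition and an oxidation.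
- Amide 6 is reduced with i-Bu2AlH (THF, −78 °C) to 3,3-dimethoxypropanal F2.
- Dianion 7, made from 4 as before, adds to this far more reactive electrophile at −78 °C. The product is ethyl 4-(2,6-dimethoxyphenyl)-5-hydroxy-7,7-dimethoxy-3-oxoheptanoate F3, a diastereomer mixture of no consequence.
- IBX in hot ethyl acetate oxidises the beta-hydroxy ketone to the 1,3-diketone 8.

**Step 14.**
- Risk: the poorly soluble triphenol may react sluggishly. The phenols may add through oxygen to the propiolate, or alkenylation may not be followed by ring closure.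
- Fallback: it sets out from 21 and comes back at 23. Unit C is built in two C–C bond-forming stages instead of one.
- Vilsmeier–Haack formylation (POCl3, DMF, MeCN, 0 °C to rt, then warm water) attacks the resorcinol ring ortho to one hydroxyl and para to the other. It gives 2,4-dihydroxy-3-{7-hydroxy-2-oxo-3-[(2-oxo-2H-chromen-7-yl)oxy]-2H-chromen-8-yl}benzaldehyde F4.
- Wittig olefination with Ph3P=CHCO2Et in refluxing N,N-diethylaniline gives ethyl (E)-3-(2,4-dihydroxy-3-{7-hydroxy-2-oxo-3-[(2-oxo-2H-chromen-7-yl)oxy]-2H-chromen-8-yl}phenyl)prop-2-enoate F5.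
- At that temperature F5 isomerises and lactonises to 23.

## Further compounds

F1 | step 6 | 2-(2-ethoxy-2-oxoethyl)-3-(2,6-dimethoxyphenyl)-4-methoxypyrylium triflate | CCOC(=O)Cc1[o+]ccc(OC)c1-c1c(OC)cccc1OC.[O-]S(=O)(=O)C(F)(F)F
F2 | step 4 | 3,3-dimethoxypropanal | COC(CC=O)OC
F3 | step 4 | ethyl 4-(2,6-dimethoxyphenyl)-5-hydroxy-7,7-dimethoxy-3-oxoheptanoate (diastereomer mixture) | CCOC(=O)CC(=O)C(C(O)CC(OC)OC)c1c(OC)cccc1OC
F4 | step 14 | 2,4-dihydroxy-3-{7-hydroxy-2-oxo-3-[(2-oxo-2H-chromen-7-yl)oxy]-2H-chromen-8-yl}benzaldehyde | O=Cc1ccc(O)c(-c2c(O)ccc3cc(Oc4ccc5ccc(=O)oc5c4)c(=O)oc23)c1O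
F5 | step 14 | ethyl (E)-3-(2,4-dihydroxy-3-{7-hydroxy-2-oxo-3-[(2-oxo-2H-chromen-7-yl)oxy]-2H-chromen-8-yl}phenyl)prop-2-enoate | CCOC(=O)/C=C/c1ccc(O)c(-c2c(O)ccc3cc(Oc4ccc5ccc(=O)oc5c4)c(=O)oc23)c1O
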